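**Retrosynthetic overview**

1. Ring B (cyclohexene C3a–C4–C5–C6–C7–C7a) is closed last, by ring-closing metathesis of a C4 isopropenyl group with a C5 vinyl group; ring A (cyclopentene C1–C2–C3–C3a–C7a) is present from the start as an R-configured 4-substituted cyclopentenone.
2. Key disconnections, made in one flask: C3a–C4 (copper-catalysed 1,4-addition of an isopropenyl Grignard reagent to the ring-A enone) and C6–C7 (Ireland–Claisen rearrangement of the C7 ester enolate onto its dienyl carbinol ester).
3. Enabling feature: C7 carries the carboxyl group and is bonded to C7a, the α-carbon of a latent C1 ketone whose β-carbon is C3a; the quaternary C6 bears an E-styryl group (C8=C9), the mark of a transposed 1-phenylallyl ester. One 2-(1-carboxyethyl)cyclopentenone ester is therefore both Michael acceptor at C3a and Claisen substrate at C7/C6.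
4. The C1 ketone is then converted into the ethyl-bearing C1=C2 olefin (enol triflate, iron-catalysed ethylation); the S,Z-dienyl carbinol comes from benzaldehyde and but-1-yne.
5. Order of ring formation: ring A (given), then ring B (step 12).

Key step: step 9

Remark: locants C1 to C7a are those of the hydrindane skeleton of 20 (C8, C9 = styryl carbons) and are used for all intermediates; the propanoate α-carbon (C7) of 6, 7 and 13 is a mixture of epimers, which does not matter because it becomes planar in step 9.

Step 1
Reactants: 1 (R)-4-[(tert-butyldimethylsilyl)oxy]cyclopent-2-en-1-one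
Product: 3 (R)-4-methylcyclopent-2-en-1-one, via trans β-silyloxy ketone 2 (not isolated)
Conditions: Me2CuLi, Et2O, −78 °C; NH4Cl work-up; then DBU, CH2Cl2, 23 °C
Reagents that add atoms: lithium dimethylcuprate, [Li+].C[Cu-]C
Why: Cuprate 1,4-addition should occur anti to the silyloxy group, and base-induced E1cB loss of silanol (addition–elimination enone transposition) then makes the methyl-bearing carbon the R-configured C3.

Step 2
Reactants: 3 (R)-4-methylcyclopent-2-en-1-one
Product: 4 (R)-2-iodo-4-methylcyclopent-2-en-1-one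
Conditions: I2, K2CO3, DMAP (cat.), THF/H2O, 23 °C
Reagents that add atoms: iodine, II
Why: Nucleophile-catalysed α-iodination of a cyclic enone (Baylis–Hillman-type addition, iodination of the enolate, elimination) should leave the C3 stereocentre untouched.

Step 3
Reactants: 4 (R)-2-iodo-4-methylcyclopent-2-en-1-one; 5 tert-butyl 2-bromopropanoate
Product: 6 tert-butyl 2-[(3R)-3-methyl-5-oxocyclopent-1-en-1-yl]propanoate (both epimers at the propanoate α-carbon)
Conditions: 5, Zn, THF, 40 °C; then 4, Pd(P(t-Bu)3)2 (5 mol %), THF, 23 °C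
Reagents that add atoms: none
Why: Negishi-type cross-coupling of the Reformatsky zinc enolate with the α-iodoenone under zerovalent palladium catalysis should attach C7 to C7a, the new α-centre forming as an inconsequential mixture.

Step 4
Reactants: 6 tert-butyl 2-[(3R)-3-methyl-5-oxocyclopent-1-en-1-yl]propanoate
Product: 7 2-[(3R)-3-methyl-5-oxocyclopent-1-en-1-yl]propanoic acid
Conditions: CF3CO2H, CH2Cl2, 0 → 23 °C
Reagents that add atoms: none
Why: Acidolysis of the tert-butyl ester (loss of 2-methylpropene) should free the acid without touching the enone.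

Step 5
Reactants: 8 benzaldehyde; 9 but-1-yne
Product: 10 (R)-1-phenylpent-2-yn-1-ol
Conditions: Me2Zn, ProPhenol ligand (10 mol %, the enantiomer that gives the R carbinol), Ph3PO (20 mol %), toluene, 0 °C
Reagents that add atoms: none
Why: Catalytic enantioselective addition of a zinc alkynylide to an aromatic aldehyde (ligand-controlled facial selectivity) sets the carbinol centre that later controls C6 and C7.

Step 6
Reactants: 10 (R)-1-phenylpent-2-yn-1-ol
Product: 11 (1S,2Z)-3-iodo-1-phenylpent-2-en-1-ol
Conditions: NaAlH2(OCH2CH2OMe)2, THF, 0 → 23 °C; EtOAc; then I2, −78 → 0 °C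
Reagents that add atoms: iodine, II
Why: Hydroxyl-directed trans-hydroalumination should place aluminium on the distal alkyne carbon cis to the carbinol carbon, and iodinolysis with retention should give the Z-iodoalkene with the carbinol centre unchanged (the descriptor changes only by priority).

Step 7
Reactants: 11 (1S,2Z)-3-iodo-1-phenylpent-2-en-1-ol
Product: 12 (1S,2Z)-3-ethyl-1-phenylpenta-2,4-dien-1-ol
Conditions: vinylboronic acid pinacol ester, PdCl2(dppf) (5 mol %), Cs2CO3, THF/H2O, 50 °C
Reagents that add atoms: 4,4,5,5-tetramethyl-2-vinyl-1,3,2-dioxaborolane, C=CB1OC(C)(C)C(C)(C)O1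
Why: Suzuki–Miyaura coupling proceeds with retention of alkene geometry, so the vinyl group (future C5) should end cis to the carbinol carbon.

Step 8
Reactants: 7 2-[(3R)-3-methyl-5-oxocyclopent-1-en-1-yl]propanoic acid; 12 (1S,2Z)-3-ethyl-1-phenylpenta-2,4-dien-1-ol
Product: 13 (1S,2Z)-3-ethyl-1-phenylpenta-2,4-dien-1-yl 2-[(3R)-3-methyl-5-oxocyclopent-1-en-1-yl]propanoate
Conditions: DCC, DMAP (cat.), CH2Cl2, 0 °C
Reagents that add atoms: none
Why: Steglich esterification under neutral conditions should acylate the ionisation-prone bis-allylic benzylic alcohol with retention at the carbinol carbon.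

Step 9
Reactants: 13 (1S,2Z)-3-ethyl-1-phenylpenta-2,4-dien-1-yl 2-[(3R)-3-methyl-5-oxocyclopent-1-en-1-yl]propanoate
Product: 17 (E)-3-ethenyl-3-ethyl-2-methyl-2-[3-methyl-5-oxo-2-(prop-1-en-2-yl)cyclopentyl]-5-phenylpent-4-enoic acid (all stereocentres as in 20), via silyl enol ether 14 (not isolated), via bis-silyl ketene acetal 15 (not isolated), via rearranged bis-silyl derivative 16 (not isolated)
Conditions: CH2=C(CH3)MgBr, CuBr·SMe2 (20 mol %), Me3SiCl, THF, −78 °C; then LiN(i-Pr)2, Me3SiCl, THF–DMPU, −78 → 60 °C; then 1 M HCl, THF, 23 °C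
Reagents that add atoms: isopropenylmagnesium bromide, C=C(C)[Mg]Br
Why: Copper-catalysed, Me3SiCl-accelerated 1,4-addition of the isopropenyl Grignard reagent to the 2-substituted cyclopentenone forms C3a–C4 and traps the C1 enolate as silyl enol ether 14; LiN(i-Pr)2/Me3SiCl then convert the only remaining acidic site (C7–H, α to the ester) into bis-silyl ketene acetal 15, whose [3,3]-sigmatropic shift (Ireland–Claisen rearrangement) through a chair transition state forms C6–C7 and gives 16, which is hydrolysed to 17. The closest known reaction types are the tandem conjugate addition/Ireland–Claisen rearrangement of allyl enoates and the ester-enolate Claisen construction of vicinal quaternary carbons. No ring is closed in this step (ring B is closed in step 12); the pericyclic array is C7, the carboxyl carbon, the ester oxygen, the carbinol carbon C9, C8 and C6. C3a is set by addition anti to the C3 methyl group; C6 and C7 are set together by 1,3-chirality transfer from the S carbinol carbon (phenyl equatorial, which also gives the E-styryl group), by the Z geometry of the C6=C8 olefin (vinyl axial) and by the ketene acetal geometry (cyclopentenyl group syn to OSiMe3 to avoid A(1,3) strain with the secondary alkoxy group, hence methyl axial); C7a is set on acidic work-up by equilibration to the all-trans cyclopentanone. The step needs 1,4-addition rather than attack on the allylic ester (secured by copper catalysis with Me3SiCl at −78 °C and the poor leaving-group ability of the carboxylate) and rearrangement at C6 rather than at the remote diene terminus (secured by the six-membered transition state).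

Step 10
Reactants: 17 (E)-3-ethenyl-3-ethyl-2-methyl-2-[3-methyl-5-oxo-2-(prop-1-en-2-yl)cyclopentyl]-5-phenylpent-4-enoic acid
Product: 18 (E)-3-ethenyl-3-ethyl-2-methyl-2-[4-methyl-5-(prop-1-en-2-yl)-2-(trifluoromethylsulfonyloxy)cyclopent-2-en-1-yl]-5-phenylpent-4-enoic acid (stereocentres as in 20)
Conditions: KN(SiMe3)2 (2.2 equiv), THF, −78 °C; then PhNTf2, −78 → 0 °C; dilute HCl work-up
Reagents that add atoms: N-phenylbis(trifluoromethanesulfonimide), O=S(=O)(N(c1ccccc1)S(=O)(=O)C(F)(F)F)C(F)(F)F
Why: Kinetic deprotonation of the ketone at the less hindered C2 methylene (C7a is tertiary and shielded by the quaternary C7) and O-triflation of the enolate should fix the C1=C2 position without epimerising C7a, the acid being carried as its potassium salt.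

Step 11
Reactants: 18 enol triflate (name as in step 10)
Product: 19 (E)-3-ethenyl-3-ethyl-2-[2-ethyl-4-methyl-5-(prop-1-en-2-yl)cyclopent-2-en-1-yl]-2-methyl-5-phenylpent-4-enoic acid (stereocentres as in 20)
Conditions: EtMgBr (3 equiv), Fe(acac)3 (5 mol %), THF/NMP, −30 → 0 °C; dilute HCl work-up
Reagents that add atoms: ethylmagnesium bromide, CC[Mg]Br
Why: Iron-catalysed cross-coupling of an alkenyl triflate with an alkyl Grignard reagent should install the C1 ethyl group with retention of the double-bond position, one equivalent of the Grignard reagent being consumed by the acid.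

Step 12
Reactants: 19 (E)-3-ethenyl-3-ethyl-2-[2-ethyl-4-methyl-5-(prop-1-en-2-yl)cyclopent-2-en-1-yl]-2-methyl-5-phenylpent-4-enoic acid
Product: 20 24-nor-spiculoic acid B
Conditions: second-generation Grubbs catalyst (5 mol %), toluene (0.005 M), 80 °C
Reagents that add atoms: none
Why: Ring-closing metathesis between the terminal vinyl group and the 1,1-disubstituted isopropenyl group should close ring B as the trisubstituted C4=C5 olefin (six-membered ring, ethene lost), the trans ring fusion following from the trans C3a/C7a substituents already in place.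

**Compound list**

1 | (R)-4-[(tert-butyldimethylsilyl)oxy]cyclopent-2-en-1-one | O=C1C=C[C@H](O[Si](C)(C)C(C)(C)C)C1 | starting material
2 | (3R,4R)-4-[(tert-butyldimethylsilyl)oxy]-3-methylcyclopentan-1-one (trans) | O=C1C[C@@H](C)[C@H](O[Si](C)(C)C(C)(C)C)C1 | intermediate
3 | (R)-4-methylcyclopent-2-en-1-one | O=C1C[C@@H](C)C=C1 | intermediate
4 | (R)-2-iodo-4-methylcyclopent-2-en-1-one | O=C1C[C@@H](C)C=C1I | intermediate
5 | tert-butyl 2-bromopropanoate (racemic) | CC(Br)C(=O)OC(C)(C)C | starting material
6 | tert-butyl 2-[(3R)-3-methyl-5-oxocyclopent-1-en-1-yl]propanoate (epimers at the α-carbon) | O=C1C[C@@H](C)C=C1C(C)C(=O)OC(C)(C)C | intermediate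
7 | 2-[(3R)-3-methyl-5-oxocyclopent-1-en-1-yl]propanoic acid (epimers at the α-carbon) | O=C1C[C@@H](C)C=C1C(C)C(=O)O | intermediate
8 | benzaldehyde | O=Cc1ccccc1 | starting material
9 | but-1-yne | CCC#C | starting material
10 | (R)-1-phenylpent-2-yn-1-ol | O[C@H](c1ccccc1)C#CCC | intermediate
11 | (1S,2Z)-3-iodo-1-phenylpent-2-en-1-ol | O[C@H](c1ccccc1)/C=C(\I)CC | intermediate
12 | (1S,2Z)-3-ethyl-1-phenylpenta-2,4-dien-1-ol | O[C@H](c1ccccc1)/C=C(\C=C)CC | intermediate
13 | (1S,2Z)-3-ethyl-1-phenylpenta-2,4-dien-1-yl 2-[(3R)-3-methyl-5-oxocyclopent-1-en-1-yl]propanoate (epimers at the α-carbon) | O=C1C[C@@H](C)C=C1C(C)C(=O)O[C@H](c1ccccc1)/C=C(\C=C)CC | intermediate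
14 | dienyl 2-[4-methyl-5-(prop-1-en-2-yl)-2-(trimethylsilyloxy)cyclopent-1-en-1-yl]propanoate, isopropenyl trans to methyl (silyl enol ether of the 1,4-adduct) | C[Si](C)(C)OC1=C(C(C)C(=O)O[C@H](c2ccccc2)/C=C(\C=C)CC)[C@@H](C(C)=C)[C@H](C)C1 | intermediate
15 | bis-silyl ketene acetal of 14 (cyclopentenyl group cis to OSiMe3, methyl cis to the dienyloxy group) | C[Si](C)(C)OC1=C(/C(C)=C(\O[Si](C)(C)C)O[C@H](c2ccccc2)/C=C(\C=C)CC)[C@@H](C(C)=C)[C@H](C)C1 | intermediate
16 | trimethylsilyl ester and C1 silyl enol ether of 17 (Claisen product before hydrolysis) | C[Si](C)(C)OC1=C([C@@](C)(C(=O)O[Si](C)(C)C)[C@](/C=C/c2ccccc2)(CC)C=C)[C@@H](C(C)=C)[C@H](C)C1 | intermediate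
17 | (E)-3-ethenyl-3-ethyl-2-methyl-2-[3-methyl-5-oxo-2-(prop-1-en-2-yl)cyclopentyl]-5-phenylpent-4-enoic acid (ring substituents all-trans; C6, C7 as in 20) | O=C1C[C@@H](C)[C@H](C(C)=C)[C@H]1[C@@](C)(C(=O)O)[C@](/C=C/c1ccccc1)(CC)C=C | intermediate
18 | C1 enol triflate of 17 (C1=C2) | O=S(=O)(OC1=C[C@@H](C)[C@H](C(C)=C)[C@H]1[C@@](C)(C(=O)O)[C@](/C=C/c1ccccc1)(CC)C=C)C(F)(F)F | intermediate
19 | (E)-3-ethenyl-3-ethyl-2-[2-ethyl-4-methyl-5-(prop-1-en-2-yl)cyclopent-2-en-1-yl]-2-methyl-5-phenylpent-4-enoic acid (stereocentres as in 20) | CCC1=C[C@@H](C)[C@H](C(C)=C)[C@H]1[C@@](C)(C(=O)O)[C@](/C=C/c1ccccc1)(CC)C=C | intermediate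
20 | 24-nor-spiculoic acid B | CCC1=C[C@@H](C)[C@@H]2C(C)=C[C@@](/C=C/c3ccccc3)(CC)[C@](C)(C(=O)O)[C@@H]12 | target

**Step count**

Total: 12 steps. Longest linear sequence: 9 steps (steps 1–4 and 8–12, from 1).

**Steps most likely to fail**

Step 9 (key step). What may go wrong: the organocopper reagent substitutes the allylic benzylic ester instead of adding to the enone, or the ketene acetal forms without geometric control, so that C7 is set unselectively. Fallback (sets out from 6, uses 12, comes back at 17): the two bond formations are separated and the ester enolate is made from a saturated ester under reagent control. Copper-catalysed addition of isopropenylmagnesium bromide to 6, followed by equilibration, should give the all-trans tert-butyl keto ester F1. CF3CO2H then gives keto acid F2, and DCC/DMAP esterification with 12 gives keto ester F3. Deprotonation of ketone (kinetic, C2) and ester with a chiral lithium amide base (or KN(SiMe3)2) in the presence of Me3SiCl gives bis-silyl derivative F4. On warming, F4 should rearrange to silyl ester F5, and acidic work-up gives 17.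

Step 12. What may go wrong: the ruthenium carbene engages the styryl double bond, or stalls at the 1,1-disubstituted isopropenyl group in the crowded diene 19, so that ring B is not closed cleanly. Fallback (sets out from 17, comes back at 20): ring B is closed before ring A is finished, on a substrate without the ring-A olefin. Ring-closing metathesis of 17 gives the trans-fused bicyclic keto acid F6. Kinetic deprotonation (KN(SiMe3)2, −78 °C) and PhNTf2 give bicyclic enol triflate F7, and iron-catalysed coupling with EtMgBr gives 20.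

Step 3. What may go wrong: the zinc enolate adds in a conjugate sense to the iodoenone, or is protonated before it transmetalates to palladium. Fallback (sets out from 3, comes back at 6): thiolate-mediated α-alkylation of the enone. Conjugate addition of PhSLi to 3 and alkylation of the resulting enolate with tert-butyl 2-(trifluoromethylsulfonyloxy)propanoate give β-phenylsulfanyl ketone F8. NaIO4 oxidation gives sulfoxide F9, and thermal syn-elimination (toluene, 80 °C) gives 6.

**Further compounds**

F1 | step 9 | tert-butyl 2-[3-methyl-5-oxo-2-(prop-1-en-2-yl)cyclopentyl]propanoate (ring substituents all-trans) | O=C1C[C@@H](C)[C@H](C(C)=C)[C@H]1C(C)C(=O)OC(C)(C)C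
F2 | step 9 | 2-[3-methyl-5-oxo-2-(prop-1-en-2-yl)cyclopentyl]propanoic acid (all-trans) | O=C1C[C@@H](C)[C@H](C(C)=C)[C@H]1C(C)C(=O)O
F3 | step 9 | (1S,2Z)-3-ethyl-1-phenylpenta-2,4-dien-1-yl ester of F2 | O=C1C[C@@H](C)[C@H](C(C)=C)[C@H]1C(C)C(=O)O[C@H](c1ccccc1)/C=C(\C=C)CC
F4 | step 9 | bis-silyl derivative of F3 (C1=C2 silyl enol ether and silyl ketene acetal) | C[Si](C)(C)OC1=C[C@@H](C)[C@H](C(C)=C)[C@H]1/C(C)=C(\O[Si](C)(C)C)O[C@H](c2ccccc2)/C=C(\C=C)CC
F5 | step 9 | rearranged trimethylsilyl ester with C1=C2 silyl enol ether | C[Si](C)(C)OC1=C[C@@H](C)[C@H](C(C)=C)[C@H]1[C@@](C)(C(=O)O[Si](C)(C)C)[C@](/C=C/c2ccccc2)(CC)C=C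
F6 | step 12 | bicyclic keto acid (20 with C1 ketone and C2 methylene in place of the ethyl-bearing olefin) | O=C1C[C@@H](C)[C@@H]2C(C)=C[C@@](/C=C/c3ccccc3)(CC)[C@](C)(C(=O)O)[C@@H]12
F7 | step 12 | C1 enol triflate of F6 | O=S(=O)(OC1=C[C@@H](C)[C@@H]2C(C)=C[C@@](/C=C/c3ccccc3)(CC)[C@](C)(C(=O)O)[C@@H]12)C(F)(F)F
F8 | step 3 | tert-butyl 2-[3-methyl-5-oxo-2-(phenylsulfanyl)cyclopentyl]propanoate (ring substituents all-trans) | O=C1C[C@@H](C)[C@H](Sc2ccccc2)[C@H]1C(C)C(=O)OC(C)(C)C
F9 | step 3 | sulfoxide of F8 | O=C1C[C@@H](C)[C@H](S(=O)c2ccccc2)[C@H]1C(C)C(=O)OC(C)(C)C
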